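Late in this flask, near 6.0 min, there is no reading yet: Monday's run, the very flask asked about, stops at 80.0 s, so you have to build the tail from the front of the curve.

- Monday's: starting material 1 M; reagent 1 M; free catalyst 1 mM; the very flask that is asked about, followed so far
- flask: starting material 1.0 M; reagent 1.00 M; free catalyst 1.0 mM; time 6.0 min

- Monday's (time / s: starting material / %, product / %): 10.0: 96.6, 3.6; 20.0: 93.3, 6.7; 30.0: 90.3, 9.9; 50.0: 84.0, 16.2; 80.0: 75.1, 25.8

(scatter of a reading: 0.3 percentage points)

- amount of starting material in percent of the starting material charged, at 40 s, 2.0 min and 6.0 min



Take the slope at both ends of Monday's readings. The first 30.0 s lose 0.00323 s⁻¹ of the charge, and the stretch from 50.0 s to 80.0 s loses 0.00297 s⁻¹. Between those stretches the mean starting material goes from 95.2% to 79.5%, so the rate fell less than the amount did. The ratio of the two logarithms comes to 0.481, a rough reading given the scatter. Call it the apparent order, the power of the remaining starting material that the rate follows.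

Now draw the curve. It leaves the charge at 0.00331 s⁻¹. A straight line at that slope reaches zero at 5.04 min, while an exponential with that slope still stands at 30.4% at 6.0 min; the order joins these two ends. Integrating gives an emptying clock of 9.69 min: the fraction left is one minus time over clock, raised to one over one minus the order. So your curve bends gently without a knee, passes 87.2% at 40 s, crosses half at 2.93 min, stands at 64.1% at 2.0 min and at 15.6% at 6.0 min, and runs into zero at the clock.

The forecast, holding that “First order in starting material fits well”, gives 86.9%, 66% and 30%, so its last value lies above mine.

The flask gives 86.9%, 63.0% and 12.4%.

    reagent + catalyst intermediate A → catalyst intermediate B (k = 260 M⁻¹ s⁻¹)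
    starting material + free catalyst → catalyst intermediate A (k = 16.0 M⁻¹ s⁻¹)
    catalyst intermediate C → catalyst intermediate D (k = 12.0 s⁻¹)
    catalyst intermediate B ⇌ by-product + catalyst intermediate C (K = 1.90 M, k = 12.0 s⁻¹)
    catalyst intermediate D → free catalyst + product (k = 15.0 s⁻¹)

Your order-based curve stands 3.2 percentage points high at 6.0 min. The starting material still standing in this flask at 6.0 min is there mainly because the run ends at that time: carried on to 60.0 min, the flask leaves 0% against 12.4%. The running short of reagent is not the reason: with the reagent held, the flask leaves 11.8% against 12.4%. Now take the rate as proportional to the catalyst charged: in a second flask with half the free catalyst, the clock becomes 19.4 min. The same order then gives 49.0% at 6.0 min, and that second flask stands at 47.0%.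

The earlier runs and the new flask stem from a simulated flask with constants of no real substance.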